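**Assumption:** p-menthane numbering is used (C1 = ring CBr(CH3), C2 = ring CHBr, C4 = ring CH, C8 = side-chain CBr, C9 = CH2Br, C10 = side-chain CH3). CIP analysis of the given SMILES gives (1S,2S,4R,8R), with both ring bromines axial and trans when the C4 side chain is equatorial.

## Retrosynthetic overview
1. 30 ⇒ 28 ⇒ 26: the C8–Br bond is made last (OH→Br with retention through a bromonium ion). The C1/C2 bromides come just before it, by trans-diaxial Br2 addition.
2. 26 ⇒ 25 ⇒ 23 ⇒ 22 ⇒ 21: the ring cannot bias C8, so C8 is set by reagent control (Sharpless epoxidation). After that only C9 and C10 are touched.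
3. 21 ⇒ 17 ⇒ 13: one carbon is added at C8 by vinyl triflate carbonylation of the methyl ketone, which comes from the acid.
4. 13 ⇒ 12: the only ring, the cyclohexene with C1=C2, is closed by ring-closing metathesis.
5. 12 ⇒ 9 ⇒ 7 ⇒ 4 + 5: the key C4–C5 bond comes from an intermolecular, auxiliary-controlled Michael addition of the titanium enolate of 4 to methyl vinyl ketone 5. This step sets C4.

## Route

Step 1
Reactants: 1 (R)-4-benzyl-1,3-oxazolidin-2-one, 2 pent-4-enoyl chloride
Product: 4 (4R)-4-benzyl-3-(pent-4-enoyl)-1,3-oxazolidin-2-one, via lithium oxazolidinide 3 (not isolated)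
Conditions: n-BuLi (1.05 equiv), THF, −78 °C; then 2 (1.1 equiv), −78 → 0 °C
Reagents that add atoms: none
Why: N-acylation of the lithiated Evans auxiliary by an acid chloride (nucleophilic acyl substitution) is fast and clean and leaves the auxiliary stereocentre untouched.

Step 2
Reactants: 4 (4R)-4-benzyl-3-(pent-4-enoyl)-1,3-oxazolidin-2-one, 5 but-3-en-2-one (methyl vinyl ketone)
Product: 7 (4R)-4-benzyl-3-[(2R)-5-oxo-2-(prop-2-en-1-yl)hexanoyl]-1,3-oxazolidin-2-one, via chlorotitanium Z-enolate 6 (not isolated)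
Conditions: TiCl4 (1.05 equiv), iPr2NEt (1.1 equiv), CH2Cl2, 0 °C, 1 h; then 5 (1.5 equiv, slow addition), 0 °C; aq NH4Cl
Reagents that add atoms: none
Why: In this intermolecular Evans titanium-enolate Michael addition, soft enolisation gives only the chelated Z-enolate, which adds to the enone terminus on the face anti to the benzyl group (same facial sense as Evans alkylation); this forms C4–C5 and sets C4 as R, and the minor diastereomer is removed by chromatography.

Step 3
Reactants: 7 Michael adduct
Product: 9 (2R)-5-oxo-2-(prop-2-en-1-yl)hexanoic acid, via peroxy acid 8 (not isolated)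
Conditions: LiOH·H2O (2 equiv), 30% H2O2 (4 equiv), THF/H2O 3:1, 0 °C; Na2SO3; then 1 M HCl to pH 2
Reagents that add atoms: hydrogen peroxide OO
Why: In this hydroperoxide cleavage of the imide, the alpha-effect nucleophile attacks the exocyclic acyl carbonyl selectively and is too weakly basic to epimerise C4, and sulfite then reduces the peroxy acid.

Step 4
Reactants: 9 (2R)-5-oxo-2-(prop-2-en-1-yl)hexanoic acid
Product: 12 (2R)-5-methyl-2-(prop-2-en-1-yl)hex-5-enoic acid, via potassium keto carboxylate 10 (not isolated), via potassium dienoate 11 (not isolated)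
Conditions: MePPh3Br (3.0 equiv), KOtBu (3.0 equiv), THF, 0 °C; then 9, 0 °C → rt; 1 M HCl, acid–base extraction
Reagents that add atoms: methyltriphenylphosphonium bromide C[P+](c1ccccc1)(c1ccccc1)c1ccccc1.[Br-]
Why: In this Wittig methylenation the carboxylate forms first, is inert to the ylide and protects the C4–H from deprotonation, so only the methyl ketone reacts.

Step 5
Reactants: 12 (2R)-5-methyl-2-(prop-2-en-1-yl)hex-5-enoic acid
Product: 13 (1R)-4-methylcyclohex-3-ene-1-carboxylic acid
Conditions: second-generation Grubbs catalyst (H2IMes)(PCy3)Cl2Ru=CHPh (2 mol%), CH2Cl2 (0.02 M), 40 °C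
Reagents that add atoms: none
Why: Ring-closing metathesis of a monosubstituted and a 1,1-disubstituted alkene closes an unstrained six-membered ring and places the alkene unambiguously at C1=C2, so C4 stays stereogenic and R.

Step 6
Reactants: 13 (1R)-4-methylcyclohex-3-ene-1-carboxylic acid
Product: 15 (1R)-N-methoxy-N,4-dimethylcyclohex-3-ene-1-carboxamide, via acyl imidazole 14 (not isolated)
Conditions: 1,1'-carbonyldiimidazole (1.2 equiv), CH2Cl2, rt, 1 h; then MeNHOMe·HCl (1.5 equiv), rt
Reagents that add atoms: N,O-dimethylhydroxylamine hydrochloride CNOC.Cl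
Why: Weinreb amide formation through the acyl imidazole runs under near-neutral conditions that do not enolise C4.

Step 7
Reactants: 15 Weinreb amide
Product: 17 1-[(1R)-4-methylcyclohex-3-en-1-yl]ethan-1-one, via magnesium hemiaminal chelate 16 (not isolated)
Conditions: MeMgBr (1.4 equiv), THF, 0 °C; cold 1 M HCl quench
Reagents that add atoms: methylmagnesium bromide C[Mg]Br
Why: In the Weinreb ketone synthesis the chelated tetrahedral adduct survives until the quench, which prevents over-addition and limits contact of the ketone with base.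

Step 8
Reactants: 17 1-[(1R)-4-methylcyclohex-3-en-1-yl]ethan-1-one
Product: 19 1-[(1R)-4-methylcyclohex-3-en-1-yl]ethenyl trifluoromethanesulfonate, via lithium enolate 18 (not isolated)
Conditions: LDA (commercial solution, 1.15 equiv), THF, −78 °C, ketone added to base; then Comins' reagent (1.2 equiv), −78 °C → −20 °C
Reagents that add atoms: N-(5-chloropyridin-2-yl)bis(trifluoromethanesulfonimide) FC(F)(F)S(=O)(=O)N(c1ccc(Cl)cn1)S(=O)(=O)C(F)(F)F
Why: Kinetic enolisation with inverse addition removes a CH3 proton rather than the hindered C4–H, and O-triflation at −78 °C traps that enolate before it can equilibrate, so C4 is not scrambled.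

Step 9
Reactants: 19 vinyl triflate
Product: 20 methyl 2-[(1R)-4-methylcyclohex-3-en-1-yl]prop-2-enoate
Conditions: Pd(OAc)2 (5 mol%), PPh3 (10 mol%), CO (1 atm), MeOH (40 equiv), Et3N (2 equiv), DMF, rt
Reagents that add atoms: carbon monoxide [C-]#[O+]; methanol CO
Why: Palladium-catalysed alkoxycarbonylation (oxidative addition of the vinyl triflate to zerovalent palladium, CO insertion, methanolysis) proceeds at room temperature and leaves the isolated ring alkene and C4 alone.

Step 10
Reactants: 20 acrylate ester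
Product: 21 2-[(1R)-4-methylcyclohex-3-en-1-yl]prop-2-en-1-ol
Conditions: iBu2AlH (2.5 equiv), CH2Cl2, −78 → 0 °C; aq Rochelle salt
Reagents that add atoms: none
Why: iBu2AlH reduces the enoate by clean 1,2-addition to the allylic alcohol without conjugate reduction.

Step 11
Reactants: 21 allylic alcohol
Product: 22 {(2R)-2-[(1R)-4-methylcyclohex-3-en-1-yl]oxiran-2-yl}methanol
Conditions: Ti(OiPr)4 (10 mol%), D-(−)-diisopropyl tartrate (12 mol%), tBuOOH (2.0 equiv, decane), 4 Å MS, CH2Cl2, −20 °C
Reagents that add atoms: tert-butyl hydroperoxide CC(C)(C)OO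
Why: Sharpless asymmetric epoxidation is hydroxyl-directed, so the ring alkene is ignored; 2-alkyl allylic alcohols react with very high reagent control, and the D-(−)-tartrate delivers oxygen to the face that makes C8 R (the L-(+)-tartrate gives the S series).

Step 12
Reactants: 22 epoxy alcohol
Product: 23 (2R)-2-[(1R)-4-methylcyclohex-3-en-1-yl]propane-1,2-diol
Conditions: LiAlH4 (1.5 equiv), THF, 0 °C → rt; Fieser work-up
Reagents that add atoms: none
Why: Hydride opens the epoxide by SN2 attack at the unhindered CH2, which becomes the C10 methyl, so the C8–O bond and its configuration are kept; the possible Payne rearrangement is degenerate and regenerates the same enantiomer.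

Step 13
Reactants: 23 diol
Product: 24 (2R)-2-hydroxy-2-[(1R)-4-methylcyclohex-3-en-1-yl]propyl 4-methylbenzenesulfonate
Conditions: TsCl (1.1 equiv), pyridine, 0 °C
Reagents that add atoms: 4-methylbenzenesulfonyl chloride Cc1ccc(cc1)S(=O)(=O)Cl
Why: Selective sulfonylation works because the primary hydroxyl reacts far faster than the tertiary one.

Step 14
Reactants: 24 hydroxy tosylate
Product: 25 (2R)-2-methyl-2-[(1R)-4-methylcyclohex-3-en-1-yl]oxirane
Conditions: K2CO3 (2 equiv), MeOH, rt
Reagents that add atoms: none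
Why: In this intramolecular Williamson closure (3-exo-tet) the C8 oxygen displaces the tosylate at C9, so C8 keeps its configuration.

Step 15
Reactants: 25 epoxide
Product: 26 (2R)-1-bromo-2-[(1R)-4-methylcyclohex-3-en-1-yl]propan-2-ol
Conditions: LiBr (3 equiv), AcOH (3 equiv), THF, rt
Reagents that add atoms: lithium bromide [Li+].[Br-]
Why: Under this weakly acidic buffer bromide opens the epoxide by SN2 attack at the unhindered C9, so the C8–O bond is never broken.

Step 16
Reactants: 26 bromohydrin
Product: 28 (2R)-1-bromo-2-[(1R,3S,4S)-3,4-dibromo-4-methylcyclohexyl]propan-2-ol, via ring bromonium bromide 27 (not isolated)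
Conditions: Br2 (1.0 equiv, 1 M in CH2Cl2, dropwise), CH2Cl2, −78 °C, dark
Reagents that add atoms: bromine BrBr
Why: In this electrophilic anti-bromination under Fürst–Plattner control, the half-chair with the C4 side chain equatorial is opened trans-diaxially at tertiary C1, so Markovnikov and diaxial preferences coincide and set C1 and C2 as S,S.

Step 17
Reactants: 28 tribromo alcohol
Product: 30 (1S,2S,4R)-1,2-dibromo-4-[(2R)-1,2-dibromopropan-2-yl]-1-methylcyclohexane, via side-chain bromonium bromide 29 (not isolated)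
Conditions: HBr (33 wt% in AcOH, 5 equiv), CH2Cl2, 0 °C, dark; recrystallise from EtOAc/EtOH
Reagents that add atoms: hydrogen bromide Br
Why: In this substitution with neighbouring-group participation, the antiperiplanar C9–Br displaces the protonated hydroxyl from the rear and bromide reopens the bromonium ion at tertiary C8 from the side water left, so the double inversion gives net retention and C8 ends as R, with no alkene present to shuttle Br+.

## Compound list
1 | (R)-4-benzyl-1,3-oxazolidin-2-one | O=C1N[C@H](Cc2ccccc2)CO1 | starting material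
2 | pent-4-enoyl chloride | C=CCCC(=O)Cl | starting material
3 | N-lithio-(R)-4-benzyl-1,3-oxazolidin-2-one | [Li]N1C(=O)OC[C@H]1Cc1ccccc1 | intermediate
4 | (4R)-4-benzyl-3-(pent-4-enoyl)-1,3-oxazolidin-2-one | C=CCCC(=O)N1C(=O)OC[C@H]1Cc1ccccc1 | intermediate
5 | but-3-en-2-one (methyl vinyl ketone) | CC(=O)C=C | starting material
6 | (Z)-trichlorotitanium enolate of 4 | C=CC/C=C(\O[Ti](Cl)(Cl)Cl)N1C(=O)OC[C@H]1Cc1ccccc1 | intermediate
7 | (4R)-4-benzyl-3-[(2R)-5-oxo-2-(prop-2-en-1-yl)hexanoyl]-1,3-oxazolidin-2-one | CC(=O)CC[C@H](CC=C)C(=O)N1C(=O)OC[C@H]1Cc1ccccc1 | intermediate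
8 | (2R)-5-oxo-2-(prop-2-en-1-yl)hexaneperoxoic acid | CC(=O)CC[C@H](CC=C)C(=O)OO | intermediate
9 | (2R)-5-oxo-2-(prop-2-en-1-yl)hexanoic acid | CC(=O)CC[C@H](CC=C)C(=O)O | intermediate
10 | potassium (2R)-5-oxo-2-(prop-2-en-1-yl)hexanoate | CC(=O)CC[C@H](CC=C)C(=O)[O-].[K+] | intermediate
11 | potassium (2R)-5-methyl-2-(prop-2-en-1-yl)hex-5-enoate | CC(=C)CC[C@H](CC=C)C(=O)[O-].[K+] | intermediate
12 | (2R)-5-methyl-2-(prop-2-en-1-yl)hex-5-enoic acid | CC(=C)CC[C@H](CC=C)C(=O)O | intermediate
13 | (1R)-4-methylcyclohex-3-ene-1-carboxylic acid | OC(=O)[C@@H]1CCC(C)=CC1 | intermediate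
14 | 1H-imidazol-1-yl[(1R)-4-methylcyclohex-3-en-1-yl]methanone | O=C(n1ccnc1)[C@@H]1CCC(C)=CC1 | intermediate
15 | (1R)-N-methoxy-N,4-dimethylcyclohex-3-ene-1-carboxamide | CON(C)C(=O)[C@@H]1CCC(C)=CC1 | intermediate
16 | bromomagnesium alkoxide of the tetrahedral MeMgBr adduct of 15 (hemiaminal carbon undefined) | CON(C)C(C)(O[Mg]Br)[C@@H]1CCC(C)=CC1 | intermediate
17 | 1-[(1R)-4-methylcyclohex-3-en-1-yl]ethan-1-one | CC(=O)[C@@H]1CCC(C)=CC1 | intermediate
18 | lithium 1-[(1R)-4-methylcyclohex-3-en-1-yl]ethen-1-olate | [Li]OC(=C)[C@@H]1CCC(C)=CC1 | intermediate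
19 | 1-[(1R)-4-methylcyclohex-3-en-1-yl]ethenyl trifluoromethanesulfonate | C=C(OS(=O)(=O)C(F)(F)F)[C@@H]1CCC(C)=CC1 | intermediate
20 | methyl 2-[(1R)-4-methylcyclohex-3-en-1-yl]prop-2-enoate | COC(=O)C(=C)[C@@H]1CCC(C)=CC1 | intermediate
21 | 2-[(1R)-4-methylcyclohex-3-en-1-yl]prop-2-en-1-ol | OCC(=C)[C@@H]1CCC(C)=CC1 | intermediate
22 | {(2R)-2-[(1R)-4-methylcyclohex-3-en-1-yl]oxiran-2-yl}methanol | OC[C@@]1(CO1)[C@@H]2CCC(C)=CC2 | intermediate
23 | (2R)-2-[(1R)-4-methylcyclohex-3-en-1-yl]propane-1,2-diol | C[C@](O)(CO)[C@@H]1CCC(C)=CC1 | intermediate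
24 | (2R)-2-hydroxy-2-[(1R)-4-methylcyclohex-3-en-1-yl]propyl 4-methylbenzenesulfonate | C[C@](O)(COS(=O)(=O)c1ccc(C)cc1)[C@@H]2CCC(C)=CC2 | intermediate
25 | (2R)-2-methyl-2-[(1R)-4-methylcyclohex-3-en-1-yl]oxirane | C[C@]1(CO1)[C@@H]2CCC(C)=CC2 | intermediate
26 | (2R)-1-bromo-2-[(1R)-4-methylcyclohex-3-en-1-yl]propan-2-ol | C[C@](O)(CBr)[C@@H]1CCC(C)=CC1 | intermediate
27 | C1/C2 bromonium bromide of 26, bromine bridging the face anti to the C4 side chain | C[C@](O)(CBr)[C@@H]1CC[C@@]2(C)[Br+][C@H]2C1.[Br-] | intermediate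
28 | (2R)-1-bromo-2-[(1R,3S,4S)-3,4-dibromo-4-methylcyclohexyl]propan-2-ol | C[C@](O)(CBr)[C@@H]1CC[C@](C)(Br)[C@@H](Br)C1 | intermediate
29 | C8/C9 bromonium bromide, bromine bridging the face opposite to the departed hydroxyl | C[C@@]1(C[Br+]1)[C@@H]2CC[C@](C)(Br)[C@@H](Br)C2.[Br-] | intermediate
30 | (1S,2S,4R)-1,2-dibromo-4-[(2R)-1,2-dibromopropan-2-yl]-1-methylcyclohexane | C[C@](Br)(CBr)[C@@H]1CC[C@](C)(Br)[C@@H](Br)C1 | target

## Step count and risks
Total step count: 17. Longest linear sequence: 17 (fully linear from 1 and 2).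

**Step 2 (titanium-enolate Michael addition).** Methyl vinyl ketone may polymerise on the Lewis acid, or the product enolate may add a second time. The fallback moves stereocontrol from the auxiliary to enamine organocatalysis.
- It sets out from 2 and 5.
- 2 is reduced with LiAlH(OtBu)3 (THF, −78 °C) to pent-4-enal F1, which can also be bought.
- F1 and 5 are stirred neat at 4 °C with (R)-α,α-diphenylprolinol methyl ether (5 mol%) and ethyl 3,4-dihydroxybenzoate (20 mol%). The enamine is attacked anti to the diphenylmethyl group and gives (2R)-5-oxo-2-(prop-2-en-1-yl)hexanal F2.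
- F2 is oxidised at once (NaClO2, NaH2PO4, 2-methylbut-2-ene, tBuOH/H2O) and comes back to the route at 9.

**Step 16 (ring bromination next to a free tertiary alcohol).** The C8 hydroxyl can capture the bromonium ion to give a bromo-cineole-type ether, and some diequatorial dibromide can form. The fallback turns the hydroxyl into a non-nucleophilic leaving group before bromination.
- It sets out from 26.
- 26 is esterified (trifluoroacetic anhydride, pyridine, CH2Cl2, 0 °C) to (2R)-1-bromo-2-[(1R)-4-methylcyclohex-3-en-1-yl]propan-2-yl trifluoroacetate F3.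
- Br2 in CH2Cl2 at −78 °C gives (2R)-1-bromo-2-[(1R,3S,4S)-3,4-dibromo-4-methylcyclohexyl]propan-2-yl trifluoroacetate F4.
- F4 is ionised with HBr in AcOH/CH2Cl2 at 0 °C through 29. This bypasses 28 and comes back to the route at 30.

**Step 17 (retentive OH→Br exchange at tertiary C8).** Ionisation may leak through an open cation, which would give the C8 epimer, E1 alkenes or a 1,2-hydride shift from C4. The fallback gives up reagent control at C8 and relies on separation of diastereomers.
- It sets out from 17.
- Wittig methylenation (MePPh3Br, KOtBu, THF, 0 °C) gives (R)-limonene F5.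
- Br2 (2.05 equiv, CH2Cl2, −20 °C, dark) adds to both alkenes. The ring reacts trans-diaxially as in step 16, and the side chain reacts without facial bias.
- The product is 30 together with (1S,2S,4R)-1,2-dibromo-4-[(2S)-1,2-dibromopropan-2-yl]-1-methylcyclohexane F6 in about equal amounts.
- The two are separated by fractional crystallisation (EtOAc/EtOH) or preparative HPLC and assigned by X-ray anomalous dispersion. The fallback comes back to the route at 30.

## Further compounds
F1 | step 2 | pent-4-enal | C=CCCC=O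
F2 | step 2 | (2R)-5-oxo-2-(prop-2-en-1-yl)hexanal | CC(=O)CC[C@H](CC=C)C=O
F3 | step 16 | (2R)-1-bromo-2-[(1R)-4-methylcyclohex-3-en-1-yl]propan-2-yl trifluoroacetate | C[C@](OC(=O)C(F)(F)F)(CBr)[C@@H]1CCC(C)=CC1
F4 | step 16 | (2R)-1-bromo-2-[(1R,3S,4S)-3,4-dibromo-4-methylcyclohexyl]propan-2-yl trifluoroacetate | C[C@](OC(=O)C(F)(F)F)(CBr)[C@@H]1CC[C@](C)(Br)[C@@H](Br)C1
F5 | step 17 | (R)-limonene | CC(=C)[C@@H]1CCC(C)=CC1
F6 | step 17 | (1S,2S,4R)-1,2-dibromo-4-[(2S)-1,2-dibromopropan-2-yl]-1-methylcyclohexane | C[C@@](Br)(CBr)[C@@H]1CC[C@](C)(Br)[C@@H](Br)C1
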